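## Retrosynthetic overview
1. C9–O acyl bond, cut last: p-coumaric acid is joined to the only aliphatic OH of (−)-lariciresinol without protecting groups.
2. The tetrahydrofuran (C7–O bond) is the only ring formed. It opens back to a p-quinone methide that carries the C9′ hydroxyl, the same quinone methide/hydroxyl closure that builds lignan furan rings in the plant. Here it is reached by dehydrogenating C2-symmetric (+)-secoisolariciresinol, not by way of pinoresinol.
3. C8–C8′ bond: radical dimerisation of two identical C6C3 units. An Evans oxazolidinone plays the part of the dirigent protein and sets C8 and C8′ (S,S) in one step.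
4. The monomer comes from dihydroferulic acid, pivaloyl chloride and (R)-4-isopropyloxazolidin-2-one in one pot. C7 (R) is relayed from C8 during the ring closure.

Assumption: the SMILES is read as 7R,8S,8′S (oxolane 2R,3S,4S). That is the p-coumarate of (−)-lariciresinol, the mirror image of the more common (+)-lariciresinol. Lignan numbering is used: the ring is O, C7, C8, C8′, C9′. C9 carries the ester and C7′ is the benzyl CH2.

## Route

Step 1
Reactants: 1 dihydroferulic acid [3-(4-hydroxy-3-methoxyphenyl)propanoic acid]; 2 (R)-4-isopropyloxazolidin-2-one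
Product: 4 (4R)-4-isopropyl-3-[3-(3-methoxy-4-pivaloyloxyphenyl)propanoyl]oxazolidin-2-one, via mixed pivalic anhydride 3 (not isolated)
Conditions: PivCl (2.2 equiv), Et3N (3.5 equiv), THF, −20 to 0 °C; then LiCl (1.2 equiv), 2 (1.0 equiv), rt, 12 h
Reagents that add atoms: pivaloyl chloride, CC(C)(C)C(=O)Cl
Why: Pivaloyl chloride esterifies the phenol and converts the acid into mixed anhydride 3, whose unhindered acyl carbon is then attacked by the LiCl-activated oxazolidinone (mixed-anhydride N-acylation of an Evans auxiliary); no new stereocentre forms and C4 of the auxiliary is untouched.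

Step 2
Reactants: 4 (4R)-imide (two equivalents)
Product: 7 (2S,3S)-1,4-bis[(4R)-4-isopropyl-2-oxooxazolidin-3-yl]-2,3-bis[(3-methoxy-4-pivaloyloxyphenyl)methyl]butane-1,4-dione, via lithium Z-enolate 5 (not isolated), via trichlorotitanium Z-enolate 6 (not isolated)
Conditions: LiN(iPr)2 (1.1 equiv), THF, −78 °C, 45 min; TiCl4 (1.1 equiv), −78 to −20 °C; chromatography, then recrystallisation
Reagents that add atoms: none
Why: This is an oxidative enolate homocoupling of an Evans imide, in which tetravalent titanium takes one electron from the chelated Z-enolate (leaving as trivalent titanium) and the two α-imidyl radicals join through the faces anti to the isopropyl groups, so the (4R)-auxiliary gives the (8S,8′S)-dimer as main diastereomer, separable from the minor (S,R) and (R,R) isomers, while the aryl pivalates have no α-hydrogen and are too hindered to react at −78 °C.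

Step 3
Reactants: 7 (S,S)-bis-imide
Product: 8 (+)-secoisolariciresinol, (2S,3S)-2,3-bis[(4-hydroxy-3-methoxyphenyl)methyl]butane-1,4-diol
Conditions: LiAlH4 (5 equiv), THF, 0 °C to rt; aq. KNaC4H4O6, adjusted to pH 5, EtOAc extraction
Reagents that add atoms: none
Why: LiAlH4 reduces both N-acyloxazolidinones to primary alcohols and cleaves both aryl pivalates in one operation, faster than any enolisation, so C8 and C8′ stay S,S.

Step 4
Reactants: 8 (+)-secoisolariciresinol
Product: 10 (−)-lariciresinol, 4-{[(3S,4S,5R)-5-(4-hydroxy-3-methoxyphenyl)-4-(hydroxymethyl)oxolan-3-yl]methyl}-2-methoxyphenol, via p-quinone methide 9 (not isolated)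
Conditions: DDQ (0.8 equiv, slow addition), dry 1,4-dioxane, rt, 1 h; filter, chromatograph, recycle recovered 8
Reagents that add atoms: none
Why: Proposed new method: DDQ removes H2 (phenolic H plus benzylic hydride) from one of the two homotopic 4-hydroxy-3-methoxybenzyl groups to give p-quinone methide 9, and the C9′ hydroxyl adds to C7 in a 5-exo-trig oxa-1,6-addition through an envelope that places the aryl group on the ring face opposite the cis-disposed C8 CH2OH and C8′ benzyl groups (7,8-trans, C7 = R, reinforced because the closure is reversible) while C8 and C8′ are untouched; the closest known reaction types are the DDQ benzylic dehydrogenation of 4-alkylphenols to quinone methides and the acid-induced cyclisation of 7-hydroxysecoisolariciresinol to lariciresinol.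

Step 5
Reactants: 10 (−)-lariciresinol; 11 (E)-p-coumaric acid
Product: 13 (−)-lariciresinol 9-O-(E)-p-coumarate (target; 7R,8S,8′S), via alkoxyphosphonium p-coumarate 12 (not isolated)
Conditions: 11 (1.1 equiv), PPh3 (1.3 equiv), DIAD (1.3 equiv), THF, 0 °C to rt
Reagents that add atoms: none
Why: In this Mitsunobu esterification only the carboxylic acid (pKa about 4.5) protonates the betaine and only the aliphatic primary OH forms the alkoxyphosphonium ion, so the three phenols stay free, and substitution occurs at the achiral C9 methylene, which leaves C7, C8, C8′ and the E-alkene unchanged.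

## Compound list
1 | dihydroferulic acid | COc1cc(CCC(=O)O)ccc1O | starting material
2 | (R)-4-isopropyloxazolidin-2-one | CC(C)[C@@H]1COC(=O)N1 | starting material
3 | 3-(3-methoxy-4-pivaloyloxyphenyl)propanoic pivalic anhydride | COc1cc(CCC(=O)OC(=O)C(C)(C)C)ccc1OC(=O)C(C)(C)C | intermediate
4 | (4R)-4-isopropyl-3-[3-(3-methoxy-4-pivaloyloxyphenyl)propanoyl]oxazolidin-2-one | COc1cc(CCC(=O)N2[C@H](C(C)C)COC2=O)ccc1OC(=O)C(C)(C)C | intermediate
5 | lithium Z-enolate of 4 | COc1cc(C/C=C(\[O-])N2[C@H](C(C)C)COC2=O)ccc1OC(=O)C(C)(C)C.[Li+] | intermediate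
6 | trichlorotitanium Z-enolate of 4 | COc1cc(C/C=C(\O[Ti](Cl)(Cl)Cl)N2[C@H](C(C)C)COC2=O)ccc1OC(=O)C(C)(C)C | intermediate
7 | (2S,3S)-bis-imide dimer | COc1cc(C[C@H](C(=O)N2[C@H](C(C)C)COC2=O)[C@H](Cc2ccc(OC(=O)C(C)(C)C)c(OC)c2)C(=O)N2[C@H](C(C)C)COC2=O)ccc1OC(=O)C(C)(C)C | intermediate
8 | (+)-(2S,3S)-secoisolariciresinol | COc1cc(C[C@H](CO)[C@H](Cc2ccc(O)c(OC)c2)CO)ccc1O | intermediate
9 | mono-p-quinone methide of 8 (C7=C1 exocyclic, C8 and C8′ as in 8) | COC1=CC(=C[C@H](CO)[C@H](Cc2ccc(O)c(OC)c2)CO)C=CC1=O | intermediate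
10 | (−)-(7R,8S,8′S)-lariciresinol | COc1cc(C[C@@H]2CO[C@@H](c3ccc(O)c(OC)c3)[C@@H]2CO)ccc1O | intermediate
11 | (E)-p-coumaric acid | O=C(O)/C=C/c1ccc(O)cc1 | starting material
12 | C9-O-triphenylphosphonium salt of 10, p-coumarate counter-ion | COc1cc(C[C@@H]2CO[C@@H](c3ccc(O)c(OC)c3)[C@@H]2CO[P+](c2ccccc2)(c2ccccc2)c2ccccc2)ccc1O.[O-]C(=O)/C=C/c1ccc(O)cc1 | intermediate
13 | lariciresinol p-coumarate | COc1cc(C[C@@H]2CO[C@@H](c3ccc(O)c(OC)c3)[C@@H]2COC(=O)/C=C/c2ccc(O)cc2)ccc1O | target

## Step count and risks
Total step count: 5. Longest linear sequence: 5 (1 → 4 → 7 → 8 → 10 → 13).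

**Most likely to fail, first: step 4.**
- Product 10 still holds an oxidisable benzyl group and a p-hydroxybenzylic C7–H, so over-oxidation competes.
- The yield per pass is capped near the statistical 40–50 %.
- Traces of acid can divert 9 into the aryltetralin cyclolariciresinol.

The fallback sets out from 8 and comes back at 10. Compound 8 is oxidised exhaustively (DDQ, 2.2 equiv, dioxane) so that both benzylic positions pass through quinone methides and both hydroxyls close. This gives the C2-symmetric furofuran (−)-pinoresinol F1, and no statistical mixture arises. One benzylic C–O bond of F1 is then cleaved by hydrogenolysis (H2, 1 atm, Pd/C, EtOH, stopped after one equivalent). Release of the bicyclic strain makes the first cleavage faster than the second, and the product is 10.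

**Second: step 2.**
- Radical dimerisation gives moderate yield and diastereoselectivity.
- TiCl4 must tolerate the guaiacyl pivalates.

The fallback sets out from 4 and comes back at 8. It replaces the dimerisation by two polar alkylations.
- The sodium enolate of 4 (NaN(SiMe3)2, THF, −78 °C) is alkylated with tert-butyl bromoacetate anti to the isopropyl group. This gives tert-butyl (3S)-4-[(4R)-4-isopropyl-2-oxooxazolidin-3-yl]-3-[(3-methoxy-4-pivaloyloxyphenyl)methyl]-4-oxobutanoate F2.
- LiBH4 (1.2 equiv, Et2O with 1 equiv H2O, 0 °C) removes the auxiliary reductively. This gives tert-butyl (3S)-4-hydroxy-3-[(3-methoxy-4-pivaloyloxyphenyl)methyl]butanoate F3.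
- F3 lactonises with catalytic TsOH in warm toluene to (4S)-4-[(3-methoxy-4-pivaloyloxyphenyl)methyl]oxolan-2-one F4.
- LiN(SiMe3)2 (THF, −78 °C) and commercial 4-benzyloxy-3-methoxybenzyl bromide alkylate F4 anti to the β-benzyl group. This gives the trans-lactone (3S,4S)-3-[(4-benzyloxy-3-methoxyphenyl)methyl]-4-[(3-methoxy-4-pivaloyloxyphenyl)methyl]oxolan-2-one F5.
- LiAlH4 opens the lactone and cleaves the pivalate to give 4-O-benzyl-(+)-secoisolariciresinol F6.
- H2 over Pd/C then gives 8.

**Third: step 5.**
- The β-branched primary alcohol reacts slowly.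
- Phenol O-alkylation or coumarate oligomers may compete.

The fallback sets out from 10 and comes back at 13. It builds the cinnamate on the lignan instead of coupling the finished acid. Meldrum's acid (1.0 equiv, toluene, 95 °C) is opened by the aliphatic OH of 10, which is more nucleophilic than the phenols. This gives the malonic half ester (−)-lariciresinol 9-O-(carboxyacetate) F7. A Knoevenagel–Doebner condensation of F7 with 4-hydroxybenzaldehyde (pyridine, catalytic piperidine, 50 °C) proceeds with decarboxylation and delivers the E-p-coumarate 13.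

## Further compounds
F1 | step 4 | (−)-(7R,7′R,8S,8′S)-pinoresinol | COc1cc([C@H]2[C@@H]3CO[C@@H](c4ccc(O)c(OC)c4)[C@@H]3CO2)ccc1O
F2 | step 2 | tert-butyl (3S)-4-[(4R)-4-isopropyl-2-oxooxazolidin-3-yl]-3-[(3-methoxy-4-pivaloyloxyphenyl)methyl]-4-oxobutanoate | COc1cc(C[C@H](C(=O)N2[C@H](C(C)C)COC2=O)CC(=O)OC(C)(C)C)ccc1OC(=O)C(C)(C)C
F3 | step 2 | tert-butyl (3S)-4-hydroxy-3-[(3-methoxy-4-pivaloyloxyphenyl)methyl]butanoate | COc1cc(C[C@H](CO)CC(=O)OC(C)(C)C)ccc1OC(=O)C(C)(C)C
F4 | step 2 | (4S)-4-[(3-methoxy-4-pivaloyloxyphenyl)methyl]oxolan-2-one | COc1cc(C[C@@H]2COC(=O)C2)ccc1OC(=O)C(C)(C)C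
F5 | step 2 | (3S,4S)-3-[(4-benzyloxy-3-methoxyphenyl)methyl]-4-[(3-methoxy-4-pivaloyloxyphenyl)methyl]oxolan-2-one | COc1cc(C[C@@H]2COC(=O)[C@H]2Cc2ccc(OCc3ccccc3)c(OC)c2)ccc1OC(=O)C(C)(C)C
F6 | step 2 | 4-O-benzyl-(+)-(2S,3S)-secoisolariciresinol | COc1cc(C[C@H](CO)[C@H](Cc2ccc(OCc3ccccc3)c(OC)c2)CO)ccc1O
F7 | step 5 | (−)-lariciresinol 9-O-(carboxyacetate) | COc1cc(C[C@@H]2CO[C@@H](c3ccc(O)c(OC)c3)[C@@H]2COC(=O)CC(=O)O)ccc1O
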